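(All runs stem from a simulated flask on assumed constants, noise included.)

Start at the late end of the runs, where the falls in E stand clear of the scatter of 2 percentage points.

common to all: Q 3.8 mM

| run | E | D | remark | time |
|---|---|---|---|---|
| south-west | 0.75 M | 0.60 mM | run made earlier |  |
| south-east | 0.75 M | 2.4 mM | run made earlier |  |
| north-east | 1.5 M | 1.2 mM | run made earlier |  |
| Monday's | 0.75 M | 1.2 mM |  | 20 min |
| Tuesday's | 0.75 M | 1.2 mM |  | 60 min |

| run | time / min | E / % | L / % | Z / % | X / % |
|---|---|---|---|---|---|
| south-west | 2.00 | 93 | 0 | 4 | 2 |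
| south-west | 3.00 | 94 | 0 | 8 | 0 |
| south-west | 5.00 | 87 | 0 | 13 | 0 |
| south-west | 8.00 | 80 | 0 | 20 | 1 |
| south-west | 15.0 | 63 | 0 | 35 | 2 |
| south-west | 25.0 | 42 | 0 | 54 | 0 |
| south-east | 4.00 | 93 | 5 | 6 | 1 |
| south-east | 8.00 | 94 | 0 | 9 | 1 |
| south-east | 12.0 | 88 | 0 | 12 | 2 |
| south-east | 15.0 | 81 | 3 | 21 | 0 |
| south-east | 20.0 | 77 | 0 | 24 | 0 |
| south-east | 25.0 | 69 | 3 | 27 | 1 |
| north-east | 2.00 | 92 | 2 | 2 | 0 |
| north-east | 6.00 | 85 | 0 | 11 | 0 |
| north-east | 12.0 | 81 | 2 | 23 | 1 |
| north-east | 15.0 | 72 | 2 | 22 | 0 |
| north-east | 25.0 | 62 | 1 | 44 | 0 |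

(each reading ± 2 percentage points)



* which of these there is most of at the end, counted by the E in it, Monday's (L / Z / E / X)
* which of these there is most of at the end, counted by the E in it, Tuesday's (L / Z / E / X)
* final amount of the leader among these, as a percentage of the E charged, in Monday's
* final amount of the leader among these, as a percentage of the E charged, in Tuesday's

Read the last rows of the south-west and south-east runs, both at 25.0 min: E stands at 42% and 69%, while L and X stay close to the scatter. Treat E as a first-order decay (pseudo-first-order), so the log of one over the share left is time over a time constant. Divide one log by the other and time drops out: 2.34.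

Now read the charges. Q minus D is 3.20 mM in the south-west run and 1.40 mM in the south-east run, a ratio of 2.29, close to the log ratio. So take each D as putting one Q out of work.

Then reckon Monday's dose as 0.650, the working catalyst times the time, with the south-west run's last row counted as one. Equal doses should leave equal shares of E, and the share left is 42% raised to the dose.

The north-east row sets a limit. Its dose of 0.812 should leave 49.4%, but it shows 62%, more E than reckoned. So hold the rule to E at 0.75 M, the charge of both new flasks.

My reckoning for Monday's leaves E leading with 56.9%. For Tuesday's, the dose of 1.95 puts Z ahead with 81.6%.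

The forecast names the same leaders, E and Z, but with different amounts: 66% and 71%. It says: “Doubling E therefore leaves k unchanged, which confirms first order”.

The flask gives E leading Monday's with 60.1%, and Z leading Tuesday's with 81.1%.

    Q + D → G (k = 440 M⁻¹ s⁻¹)
    X → L (k = 1.00 s⁻¹)
    E + Q → X (k = 0.210 M⁻¹ s⁻¹)
    L → Q + Z (k = 0.760 s⁻¹)

Monday's dose of 0.650 was reckoned to leave 56.9% of E, and the flask leaves 60.1%. At Monday's end D stands at 0% of its charge and G holds 31.6% of the catalyst, and D's charge is 31.6% of Q's. Take the neighbour of Monday's charged with 0.015 M of Q, with the same D and time. Its dose is 3.45, so reckon E at 5.01%. In that neighbour G holds 8.00% of the catalyst, and E ends at 4.38%.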